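**Plan**
Numbering: spiro[4.5]decane C1 (CHOH), C2 (side-chain carbon), C5 (spiro), C6 (C(CH3)OH), C9 (alkylidene carbon), C10 (hydroxypropyl carbon); Cs is the side-chain carbon bonded to C2; ring A is the cyclopentane, ring B the cyclohexane.
Feature: in ring B the oxygen-bearing C6 and the enal-bearing C9 sit 1,4 to each other across C7–C8, so ring B is a hidden cyclohexane-1,4-dione whose C7–C8 bond joins the α-carbons of two methyl ketones hung on C5 and C10.
Cuts (last-formed first): acetate and enal oxidation level; the bond between the alkylidene CH on Cs and the dienyl unit (Stille); Cs–C2 (carbenoid C–H insertion from the C1 oxygen); C6–CH3; C9=C (olefination); C7–C8; C5–C10 (allylation).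
Forward: ring A comes from 2-acetylcyclopentanone; iridium-catalysed allylation joins C5–C10; Wacker oxidation gives the second methyl ketone; anodic coupling of the bis(silyl enol ether) closes ring B; then C9, C6, the C1/C2 lactone and the triene are added.
Stereochemistry: C5 and C10 from the chiral iridium catalyst; C1 by hydride attack anti to the C10 branch; C6 by equatorial methyl addition anti to the axial C10 arm; C2 by cis ring fusion in the C–H insertion; enal geometry from the olefination, the Z alkene from a chelated enol triflate, the E alkene from the stannane.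

Key step: step 12

Abbreviations: TBDPS = tert-butyldiphenylsilyl, TES = triethylsilyl, Piv = 2,2-dimethylpropanoyl, Tf = trifluoromethanesulfonyl, TBD = 1,5,7-triazabicyclo[4.4.0]dec-5-ene.
Assumption: the iridium–phosphoramidite catalyst is taken to control both new centres in step 7 as it does for cyclic β-keto esters, with the ligand antipode chosen to give the (2R,3′R) isomer 10.

**Fragment A: allyl carbonate**

Step 1
Reactants: 1 pent-4-yn-1-ol
Product: 2 tert-butyl(pent-4-yn-1-yloxy)diphenylsilane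
Conditions: TBDPSCl, imidazole, CH2Cl2, 0 → 25 °C
Reagents that add atoms: tert-butyl(chloro)diphenylsilane, CC(C)(C)[Si](Cl)(c1ccccc1)c1ccccc1
Why: Routine silyl ether formation masks the future C10 arm hydroxyl with a group that should tolerate every later base, hydride and the electrolysis.

Step 2
Reactants: 2 tert-butyl(pent-4-yn-1-yloxy)diphenylsilane
Product: 3 6-(tert-butyldiphenylsilyloxy)hex-2-yn-1-ol
Conditions: n-BuLi, THF, −78 °C; (CH2O)n, −78 → 25 °C
Reagents that add atoms: formaldehyde (from paraformaldehyde), C=O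
Why: Addition of the lithium acetylide to formaldehyde is the standard one-carbon homologation to a propargylic alcohol.

Step 3
Reactants: 3 6-(tert-butyldiphenylsilyloxy)hex-2-yn-1-ol
Product: 4 (E)-6-(tert-butyldiphenylsilyloxy)hex-2-en-1-ol
Conditions: NaAlH2(OCH2CH2OMe)2, THF, 0 → 25 °C
Reagents that add atoms: none
Why: Hydroxyl-directed trans-hydroalumination of the propargylic alcohol followed by protonolysis should give only the E allylic alcohol.

Step 4
Reactants: 4 (E)-6-(tert-butyldiphenylsilyloxy)hex-2-en-1-ol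
Product: 5 (E)-6-(tert-butyldiphenylsilyloxy)hex-2-en-1-yl methyl carbonate
Conditions: ClCO2Me, pyridine, CH2Cl2, 0 °C
Reagents that add atoms: methyl chloroformate, COC(=O)Cl
Why: O-Acylation gives the linear allylic methyl carbonate, the usual electrophile for iridium-catalysed allylic substitution.

**Fragment B: dienylstannane**

Step 5
Reactants: 6 6-methylhept-5-en-2-one
Product: 7 6-methylhepta-1,5-dien-2-yl trifluoromethanesulfonate
Conditions: LiN(i-Pr)2, THF, −78 °C; PhNTf2, −78 → 0 °C
Reagents that add atoms: N-phenylbis(trifluoromethanesulfonimide), O=S(=O)(N(c1ccccc1)S(=O)(=O)C(F)(F)F)C(F)(F)F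
Why: Kinetic deprotonation of the methyl ketone at the methyl group and O-sulfonylation (enol triflate formation) should give the 1,1-disubstituted alkenyl triflate.

Step 6
Reactants: 7 6-methylhepta-1,5-dien-2-yl trifluoromethanesulfonate
Product: 8 tributyl[(1E)-7-methyl-3-methylideneocta-1,6-dien-1-yl]stannane
Conditions: (E)-Bu3SnCH=CHSnBu3 (2.5 equiv), Pd(PPh3)4 (5 mol%), LiCl, THF, 65 °C
Reagents that add atoms: (E)-1,2-bis(tributylstannyl)ethene, CCCC[Sn](CCCC)(CCCC)/C=C/[Sn](CCCC)(CCCC)CCCC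
Why: Stille coupling of an alkenyl triflate with an excess of the bis-stannane should stop after one coupling and transfer the E-stannylvinyl unit with retention.

**Main line**

Step 7
Reactants: 9 2-acetylcyclopentan-1-one; 5 (E)-6-(tert-butyldiphenylsilyloxy)hex-2-en-1-yl methyl carbonate
Product: 10 (2R)-2-acetyl-2-[(3R)-6-(tert-butyldiphenylsilyloxy)hex-1-en-3-yl]cyclopentan-1-one
Conditions: [Ir(cod)Cl]2 (2 mol%), chiral BINOL-derived N-aryl phosphoramidite (4 mol%), TBD (10 mol%), LiBr, THF, 25 °C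
Reagents that add atoms: none
Why: Iridium-catalysed asymmetric allylic alkylation attacks the substituted allyl terminus (branched product), and the chiral iridacycle should fix both the allylic centre C10 and the enolate face at C5, as it does with cyclic β-keto esters.

Step 8
Reactants: 10 (2R)-2-acetyl-2-[(3R)-6-(tert-butyldiphenylsilyloxy)hex-1-en-3-yl]cyclopentan-1-one
Product: 11 1-[(1S,2R)-2-hydroxy-1-[(3R)-6-(tert-butyldiphenylsilyloxy)hex-1-en-3-yl]cyclopentyl]ethan-1-one
Conditions: LiAlH(Ot-Bu)3, THF, −78 → −20 °C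
Reagents that add atoms: none
Why: In this diastereoselective hydride reduction the tied-back ring carbonyl should react before the tert-alkyl methyl ketone, and hydride should come from the face of the flat acetyl group, anti to the branched C10 substituent, so that the new C1 hydroxyl is cis to C10 (1R in target numbering).

Step 9
Reactants: 11 1-[(1S,2R)-2-hydroxy-1-[(3R)-6-(tert-butyldiphenylsilyloxy)hex-1-en-3-yl]cyclopentyl]ethan-1-one
Product: 12 (1R,2S)-2-acetyl-2-[(3R)-6-(tert-butyldiphenylsilyloxy)hex-1-en-3-yl]cyclopentyl 2,2-dimethylpropanoate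
Conditions: PivCl, DMAP, pyridine, CH2Cl2, 40 °C
Reagents that add atoms: pivaloyl chloride, CC(C)(C)C(Cl)=O
Why: Esterification with a pivalate, which has no α-hydrogen and is not oxidised at the anode, masks C1 through enolisation and electrolysis and also blocks retro-aldol opening of the β-hydroxy ketone.

Step 10
Reactants: 12 (1R,2S)-2-acetyl-2-[(3R)-6-(tert-butyldiphenylsilyloxy)hex-1-en-3-yl]cyclopentyl 2,2-dimethylpropanoate
Product: 13 (1R,2S)-2-acetyl-2-[(3S)-6-(tert-butyldiphenylsilyloxy)-2-oxohexan-3-yl]cyclopentyl 2,2-dimethylpropanoate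
Conditions: PdCl2 (10 mol%), CuCl (1 equiv), O2 (1 atm), DMF/H2O 7:1, 25 °C
Reagents that add atoms: water, O
Why: Tsuji–Wacker oxidation of the terminal vinyl group of an α-allyl ketone gives the Markovnikov methyl ketone, the classical route to 1,4-diketones, without touching C10.

Step 11
Reactants: 13 (1R,2S)-2-acetyl-2-[(3S)-6-(tert-butyldiphenylsilyloxy)-2-oxohexan-3-yl]cyclopentyl 2,2-dimethylpropanoate
Product: 14 (1R,2S)-2-[1-(trimethylsilyloxy)ethenyl]-2-[(3S)-6-(tert-butyldiphenylsilyloxy)-2-(trimethylsilyloxy)hex-1-en-3-yl]cyclopentyl 2,2-dimethylpropanoate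
Conditions: Me3SiCl (6 equiv), Et3N, THF, −78 °C; LiN(i-Pr)2 (2.5 equiv) added slowly
Reagents that add atoms: chlorotrimethylsilane, C[Si](C)(C)Cl
Why: Kinetic enol silylation with in-situ quench traps each methyl-side enolate as it forms, so the 1,4-diketone cannot close to a cyclopentenone by aldol reaction and the hindered C10–H is left alone.

Step 12
Reactants: 14 (1R,2S)-2-[1-(trimethylsilyloxy)ethenyl]-2-[(3S)-6-(tert-butyldiphenylsilyloxy)-2-(trimethylsilyloxy)hex-1-en-3-yl]cyclopentyl 2,2-dimethylpropanoate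
Product: 15 (1R,5S,10S)-10-[3-(tert-butyldiphenylsilyloxy)propyl]-6,9-dioxospiro[4.5]decan-1-yl 2,2-dimethylpropanoate
Conditions: undivided cell, reticulated vitreous carbon anode, Pt cathode, constant current (about 2.2 F/mol), LiClO4 (0.1 M), 2,6-lutidine, MeOH (10 equiv), MeCN/CH2Cl2 4:1, 5 mM, 0 °C
Reagents that add atoms: none
Why: Proposed new method: removal of one electron from one silyl enol ether at the anode should give a radical cation whose CH2 terminus bonds to the CH2 terminus of the neighbouring enol ether (C7–C8), after which a second electron is lost and methanol takes up both trimethylsilyl groups to leave the C6 and C9 carbonyls. The closest known chemistry is the intramolecular oxidative coupling of bis(silyl enol ethers) to cyclic 1,4-diketones with (NH4)2Ce(NO3)6 or Cu(OTf)2, together with anodic couplings of silyl enol ether radical cations with tethered enol ethers and furans. Ring B closes as a six-membered ring with both enol C=C bonds inside it (6-endo-trig at the accepting alkene). No stereocentre is formed, and C1, C5 and C10 are not touched. The step needs ring closure to outrun intermolecular coupling and needs no other group to be oxidised: high dilution and the short C5–C10 link between the two enol ethers favour closure, and the pivalate, the silyl ethers and the phenyl rings on silicon are oxidised only at clearly higher potential.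

Step 13
Reactants: 15 (1R,5S,10S)-10-[3-(tert-butyldiphenylsilyloxy)propyl]-6,9-dioxospiro[4.5]decan-1-yl 2,2-dimethylpropanoate
Product: 16 ethyl (2E)-2-[(1R,5S,10R)-10-[3-(tert-butyldiphenylsilyloxy)propyl]-6-oxo-1-(pivaloyloxy)spiro[4.5]decan-9-ylidene]propanoate
Conditions: (EtO)2P(O)CH(CH3)CO2Et, NaH, DME, 0 → 70 °C
Reagents that add atoms: triethyl 2-phosphonopropionate, CCOC(=O)C(C)P(=O)(OCC)OCC
Why: Horner–Wadsworth–Emmons olefination should pick the C9 carbonyl, since C6 is flanked by the quaternary spiro carbon, and should place the ester anti to the more substituted C10 side, as it does with 2-substituted cyclohexanones, with any minor isomer removed by chromatography.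

Step 14
Reactants: 16 ethyl (2E)-2-[(1R,5S,10R)-10-[3-(tert-butyldiphenylsilyloxy)propyl]-6-oxo-1-(pivaloyloxy)spiro[4.5]decan-9-ylidene]propanoate
Product: 17 ethyl (2E)-2-[(1R,5S,6S,10R)-6-hydroxy-6-methyl-10-[3-(tert-butyldiphenylsilyloxy)propyl]-1-(pivaloyloxy)spiro[4.5]decan-9-ylidene]propanoate
Conditions: MeLi, CeCl3, THF, −78 °C
Reagents that add atoms: methyllithium, [Li]C
Why: Organocerium 1,2-addition tolerates the hindered, enolisable ketone and leaves the esters alone at −78 °C; allylic strain with the alkylidene methyl holds the C10 arm axial, so methyl should enter equatorially on the opposite face and leave the C6 hydroxyl cis to the arm (6S).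

Step 15
Reactants: 17 ethyl (2E)-2-[(1R,5S,6S,10R)-6-hydroxy-6-methyl-10-[3-(tert-butyldiphenylsilyloxy)propyl]-1-(pivaloyloxy)spiro[4.5]decan-9-ylidene]propanoate
Product: 18 the 6-O-triethylsilyl ether of 17
Conditions: Et3SiOTf, 2,6-lutidine, CH2Cl2, 0 °C
Reagents that add atoms: triethylsilyl trifluoromethanesulfonate, CC[Si](CC)(CC)OS(=O)(=O)C(F)(F)F
Why: Silylation with a silyl triflate caps the tertiary alcohol so that it cannot capture the rhodium carbenoid by O–H insertion in step 19.

Step 16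
Reactants: 18 the 6-O-triethylsilyl ether of 17
Product: 19 (1R,5S,6S,10R)-9-[(E)-1-hydroxypropan-2-ylidene]-6-methyl-10-[3-(tert-butyldiphenylsilyloxy)propyl]-6-(triethylsilyloxy)spiro[4.5]decan-1-ol
Conditions: i-Bu2AlH (6 equiv), CH2Cl2, −78 → 0 °C
Reagents that add atoms: none
Why: Hydride reduction with i-Bu2AlH turns the conjugated ester into the allylic alcohol by 1,2-addition and cleaves the pivalate in the same operation, while the silyl ethers stay in place.

Step 17
Reactants: 19 (1R,5S,6S,10R)-9-[(E)-1-hydroxypropan-2-ylidene]-6-methyl-10-[3-(tert-butyldiphenylsilyloxy)propyl]-6-(triethylsilyloxy)spiro[4.5]decan-1-ol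
Product: 20 (1R,5S,6S,10R)-9-[(E)-1-(tert-butyldiphenylsilyloxy)propan-2-ylidene]-6-methyl-10-[3-(tert-butyldiphenylsilyloxy)propyl]-6-(triethylsilyloxy)spiro[4.5]decan-1-ol
Conditions: TBDPSCl, imidazole, CH2Cl2, 0 °C
Reagents that add atoms: tert-butyl(chloro)diphenylsilane, CC(C)(C)[Si](Cl)(c1ccccc1)c1ccccc1
Why: Selective silylation should take the primary allylic hydroxyl and leave the neopentyl-type secondary C1 hydroxyl free.

Step 18
Reactants: 20 (1R,5S,6S,10R)-9-[(E)-1-(tert-butyldiphenylsilyloxy)propan-2-ylidene]-6-methyl-10-[3-(tert-butyldiphenylsilyloxy)propyl]-6-(triethylsilyloxy)spiro[4.5]decan-1-ol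
Product: 22 the C1 diazoacetate of 20, via tosylhydrazone ester 21 (not isolated)
Conditions: TsNHN=CHCOCl, PhNMe2, CH2Cl2, 0 °C; then Et3N
Reagents that add atoms: glyoxylic acid chloride 4-methylbenzenesulfonylhydrazone, Cc1ccc(cc1)S(=O)(=O)NN=CC(Cl)=O
Why: Acylation with the glyoxylyl chloride tosylhydrazone and base-induced loss of sulfinate (Corey–Myers diazoacetate synthesis) is the established one-flask route to diazoacetates of hindered alcohols.

Step 19
Reactants: 22 the C1 diazoacetate of 20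
Product: 23 the cis-fused γ-lactone C1–O–C(=O)–CH2–C2, (1R,2S,5S,6S,10R)
Conditions: Rh2(NHCOCH3)4 (1 mol%), CH2Cl2, 40 °C, slow addition
Reagents that add atoms: none
Why: Rhodium-carbenoid intramolecular C–H insertion of cycloalkyl diazoacetates forms five-membered lactones, and here C2–H is the only C–H in a 1,5-relationship (C5 is quaternary), so insertion with retention into the C2–H cis to the ester oxygen should set C2 (2S) through the required cis ring fusion.

Step 20
Reactants: 23 the cis-fused γ-lactone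
Product: 24 the (Z)-α-(hydroxymethylene) lactone
Conditions: NaH, HCO2Et, THF, 0 → 25 °C; 1 M HCl work-up
Reagents that add atoms: ethyl formate, CCOC=O
Why: Claisen formylation of the lactone enolate gives the α-formyl lactone, which should rest as the hydrogen-bonded enol with OH cis to the lactone carbonyl.

Step 21
Reactants: 24 the (Z)-α-(hydroxymethylene) lactone
Product: 25 the (Z)-enol triflate of 24
Conditions: NaH, THF, 0 °C; PhNTf2, 0 → 25 °C
Reagents that add atoms: N-phenylbis(trifluoromethanesulfonimide), O=S(=O)(N(c1ccccc1)S(=O)(=O)C(F)(F)F)C(F)(F)F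
Why: O-Sulfonylation of the sodium-chelated enolate (enol triflate formation under chelation control, as used for Z triflates of β-keto esters) should keep the oxygen cis to the lactone carbonyl.

Step 22
Reactants: 25 the (Z)-enol triflate of 24; 8 tributyl[(1E)-7-methyl-3-methylideneocta-1,6-dien-1-yl]stannane
Product: 26 the (Z)-α-[(2E)-8-methyl-4-methylidenenona-2,7-dien-1-ylidene] lactone
Conditions: Pd2(dba)3 (5 mol%), AsPh3 (20 mol%), LiCl, NMP, 25 °C
Reagents that add atoms: none
Why: Stille coupling of the electron-poor enol triflate with the dienylstannane proceeds with retention at both partners, giving the Z alkylidene and the E diene of the side chain.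

Step 23
Reactants: 26 the (Z)-α-[(2E)-8-methyl-4-methylidenenona-2,7-dien-1-ylidene] lactone
Product: 27 (1R,2S,5S,6S,10R)-2-[(2Z,4E)-1-hydroxy-10-methyl-6-methylideneundeca-2,4,9-trien-2-yl]-9-[(E)-1-(tert-butyldiphenylsilyloxy)propan-2-ylidene]-6-methyl-10-[3-(tert-butyldiphenylsilyloxy)propyl]-6-(triethylsilyloxy)spiro[4.5]decan-1-ol
Conditions: i-Bu2AlH (4 equiv), CH2Cl2, −78 → −20 °C
Reagents that add atoms: none
Why: Hydride reduction of the alkylidene lactone by 1,2-addition opens it to the C1 alcohol and the primary allylic alcohol without changing the alkene geometry fixed by the ring.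

Step 24
Reactants: 27 the diol above
Product: 28 the primary allylic acetate of 27
Conditions: Ac2O, pyridine, CH2Cl2, −20 → 0 °C
Reagents that add atoms: acetic anhydride, CC(=O)OC(C)=O
Why: Selective O-acetylation should take the primary allylic hydroxyl, because the secondary C1 hydroxyl is neopentyl-like and shielded by the cis C2 substituent.

Step 25
Reactants: 28 the primary allylic acetate of 27
Product: 29 the desilylated tetraol monoacetate (free hydroxyls at C1, C6, the C10 arm and the C9 alkylidene CH2OH)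
Conditions: HF·pyridine, pyridine, THF, 0 → 25 °C
Reagents that add atoms: none
Why: Buffered fluoride desilylation removes both primary TBDPS ethers and the tertiary TES ether under conditions that an allylic acetate and a triene should survive.

Step 26
Reactants: 29 the desilylated tetraol monoacetate
Product: 30 CNP0204268.1, [(2Z,4E)-2-[(1R,2S,5S,6S,10R)-1,6-dihydroxy-10-(3-hydroxypropyl)-6-methyl-9-[(E)-1-oxopropan-2-ylidene]spiro[4.5]decan-2-yl]-10-methyl-6-methylideneundeca-2,4,9-trienyl] acetate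
Conditions: MnO2 (activated, 20 equiv), CH2Cl2, 25 °C
Reagents that add atoms: none
Why: Allylic oxidation with MnO2 should convert only the allylic CH2OH on the C9 alkylidene to the enal, leaving the saturated primary, the homoallylic secondary and the tertiary alcohols.

**Compound list**
1 | pent-4-yn-1-ol | C#CCCCO | starting material
2 | tert-butyl(pent-4-yn-1-yloxy)diphenylsilane | C#CCCCO[Si](c1ccccc1)(c1ccccc1)C(C)(C)C | intermediate
3 | 6-(tert-butyldiphenylsilyloxy)hex-2-yn-1-ol | OCC#CCCCO[Si](c1ccccc1)(c1ccccc1)C(C)(C)C | intermediate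
4 | (E)-6-(tert-butyldiphenylsilyloxy)hex-2-en-1-ol | OC/C=C/CCCO[Si](c1ccccc1)(c1ccccc1)C(C)(C)C | intermediate
5 | (E)-6-(tert-butyldiphenylsilyloxy)hex-2-en-1-yl methyl carbonate | COC(=O)OC/C=C/CCCO[Si](c1ccccc1)(c1ccccc1)C(C)(C)C | intermediate
6 | 6-methylhept-5-en-2-one | CC(=O)CCC=C(C)C | starting material
7 | 6-methylhepta-1,5-dien-2-yl trifluoromethanesulfonate | C=C(OS(=O)(=O)C(F)(F)F)CCC=C(C)C | intermediate
8 | tributyl[(1E)-7-methyl-3-methylideneocta-1,6-dien-1-yl]stannane | CCCC[Sn](CCCC)(CCCC)/C=C/C(=C)CCC=C(C)C | intermediate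
9 | 2-acetylcyclopentan-1-one | CC(=O)C1CCCC1=O | starting material
10 | (2R)-2-acetyl-2-[(3R)-6-(tert-butyldiphenylsilyloxy)hex-1-en-3-yl]cyclopentan-1-one | C1CC[C@](C(C)=O)([C@H](CCCO[Si](c2ccccc2)(c2ccccc2)C(C)(C)C)C=C)C1=O | intermediate
11 | 1-[(1S,2R)-2-hydroxy-1-[(3R)-6-(tert-butyldiphenylsilyloxy)hex-1-en-3-yl]cyclopentyl]ethan-1-one | C1CC[C@](C(C)=O)([C@H](CCCO[Si](c2ccccc2)(c2ccccc2)C(C)(C)C)C=C)[C@@H]1O | intermediate
12 | (1R,2S)-2-acetyl-2-[(3R)-6-(tert-butyldiphenylsilyloxy)hex-1-en-3-yl]cyclopentyl 2,2-dimethylpropanoate | C1CC[C@](C(C)=O)([C@H](CCCO[Si](c2ccccc2)(c2ccccc2)C(C)(C)C)C=C)[C@@H]1OC(=O)C(C)(C)C | intermediate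
13 | (1R,2S)-2-acetyl-2-[(3S)-6-(tert-butyldiphenylsilyloxy)-2-oxohexan-3-yl]cyclopentyl 2,2-dimethylpropanoate | C1CC[C@](C(C)=O)([C@H](CCCO[Si](c2ccccc2)(c2ccccc2)C(C)(C)C)C(C)=O)[C@@H]1OC(=O)C(C)(C)C | intermediate
14 | (1R,2S)-2-[1-(trimethylsilyloxy)ethenyl]-2-[(3S)-6-(tert-butyldiphenylsilyloxy)-2-(trimethylsilyloxy)hex-1-en-3-yl]cyclopentyl 2,2-dimethylpropanoate (bis(silyl enol ether), key-step precursor) | C1CC[C@](C(=C)O[Si](C)(C)C)([C@H](CCCO[Si](c2ccccc2)(c2ccccc2)C(C)(C)C)C(=C)O[Si](C)(C)C)[C@@H]1OC(=O)C(C)(C)C | intermediate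
15 | (1R,5S,10S)-10-[3-(tert-butyldiphenylsilyloxy)propyl]-6,9-dioxospiro[4.5]decan-1-yl 2,2-dimethylpropanoate (key-step product) | C1CC[C@]2([C@H](CCCO[Si](c3ccccc3)(c3ccccc3)C(C)(C)C)C(=O)CCC2=O)[C@@H]1OC(=O)C(C)(C)C | intermediate
16 | ethyl (2E)-2-[(1R,5S,10R)-10-[3-(tert-butyldiphenylsilyloxy)propyl]-6-oxo-1-(pivaloyloxy)spiro[4.5]decan-9-ylidene]propanoate | C1CC[C@]2([C@H](CCCO[Si](c3ccccc3)(c3ccccc3)C(C)(C)C)/C(=C(\C)C(=O)OCC)CCC2=O)[C@@H]1OC(=O)C(C)(C)C | intermediate
17 | ethyl (2E)-2-[(1R,5S,6S,10R)-6-hydroxy-6-methyl-10-[3-(tert-butyldiphenylsilyloxy)propyl]-1-(pivaloyloxy)spiro[4.5]decan-9-ylidene]propanoate | C1CC[C@]2([C@H](CCCO[Si](c3ccccc3)(c3ccccc3)C(C)(C)C)/C(=C(\C)C(=O)OCC)CC[C@]2(C)O)[C@@H]1OC(=O)C(C)(C)C | intermediate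
18 | 6-O-triethylsilyl ether of 17 | C1CC[C@]2([C@H](CCCO[Si](c3ccccc3)(c3ccccc3)C(C)(C)C)/C(=C(\C)C(=O)OCC)CC[C@]2(C)O[Si](CC)(CC)CC)[C@@H]1OC(=O)C(C)(C)C | intermediate
19 | (1R,5S,6S,10R)-9-[(E)-1-hydroxypropan-2-ylidene]-6-methyl-10-[3-(tert-butyldiphenylsilyloxy)propyl]-6-(triethylsilyloxy)spiro[4.5]decan-1-ol | C1CC[C@]2([C@H](CCCO[Si](c3ccccc3)(c3ccccc3)C(C)(C)C)/C(=C(\C)CO)CC[C@]2(C)O[Si](CC)(CC)CC)[C@@H]1O | intermediate
20 | (1R,5S,6S,10R)-9-[(E)-1-(tert-butyldiphenylsilyloxy)propan-2-ylidene]-6-methyl-10-[3-(tert-butyldiphenylsilyloxy)propyl]-6-(triethylsilyloxy)spiro[4.5]decan-1-ol | C1CC[C@]2([C@H](CCCO[Si](c3ccccc3)(c3ccccc3)C(C)(C)C)/C(=C(\C)CO[Si](c3ccccc3)(c3ccccc3)C(C)(C)C)CC[C@]2(C)O[Si](CC)(CC)CC)[C@@H]1O | intermediate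
21 | C1 ester of 20 with glyoxylic acid 4-methylbenzenesulfonylhydrazone | C1CC[C@]2([C@H](CCCO[Si](c3ccccc3)(c3ccccc3)C(C)(C)C)/C(=C(\C)CO[Si](c3ccccc3)(c3ccccc3)C(C)(C)C)CC[C@]2(C)O[Si](CC)(CC)CC)[C@@H]1OC(=O)C=NNS(=O)(=O)c4ccc(C)cc4 | intermediate (not isolated)
22 | C1 diazoacetate of 20 | C1CC[C@]2([C@H](CCCO[Si](c3ccccc3)(c3ccccc3)C(C)(C)C)/C(=C(\C)CO[Si](c3ccccc3)(c3ccccc3)C(C)(C)C)CC[C@]2(C)O[Si](CC)(CC)CC)[C@@H]1OC(=O)C=[N+]=[N-] | intermediate
23 | cis-fused γ-lactone (C1–O–C(=O)–CH2–C2), (1R,2S,5S,6S,10R) | O=C1C[C@@H]2CC[C@]3([C@H](CCCO[Si](c4ccccc4)(c4ccccc4)C(C)(C)C)/C(=C(\C)CO[Si](c4ccccc4)(c4ccccc4)C(C)(C)C)CC[C@]3(C)O[Si](CC)(CC)CC)[C@@H]2O1 | intermediate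
24 | (Z)-α-(hydroxymethylene) lactone (OH cis to C=O) | O=C1/C(=C\O)[C@@H]2CC[C@]3([C@H](CCCO[Si](c4ccccc4)(c4ccccc4)C(C)(C)C)/C(=C(\C)CO[Si](c4ccccc4)(c4ccccc4)C(C)(C)C)CC[C@]3(C)O[Si](CC)(CC)CC)[C@@H]2O1 | intermediate
25 | (Z)-enol triflate of 24 | O=C1/C(=C\OS(=O)(=O)C(F)(F)F)[C@@H]2CC[C@]3([C@H](CCCO[Si](c4ccccc4)(c4ccccc4)C(C)(C)C)/C(=C(\C)CO[Si](c4ccccc4)(c4ccccc4)C(C)(C)C)CC[C@]3(C)O[Si](CC)(CC)CC)[C@@H]2O1 | intermediate
26 | (Z)-α-[(2E)-8-methyl-4-methylidenenona-2,7-dien-1-ylidene] lactone | O=C1/C(=C\C=C\C(=C)CCC=C(C)C)[C@@H]2CC[C@]3([C@H](CCCO[Si](c4ccccc4)(c4ccccc4)C(C)(C)C)/C(=C(\C)CO[Si](c4ccccc4)(c4ccccc4)C(C)(C)C)CC[C@]3(C)O[Si](CC)(CC)CC)[C@@H]2O1 | intermediate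
27 | (1R,2S,5S,6S,10R)-2-[(2Z,4E)-1-hydroxy-10-methyl-6-methylideneundeca-2,4,9-trien-2-yl]-9-[(E)-1-(tert-butyldiphenylsilyloxy)propan-2-ylidene]-6-methyl-10-[3-(tert-butyldiphenylsilyloxy)propyl]-6-(triethylsilyloxy)spiro[4.5]decan-1-ol | C=C(/C=C/C=C(\CO)[C@@H]1CC[C@]2([C@H](CCCO[Si](c3ccccc3)(c3ccccc3)C(C)(C)C)/C(=C(\C)CO[Si](c3ccccc3)(c3ccccc3)C(C)(C)C)CC[C@]2(C)O[Si](CC)(CC)CC)[C@@H]1O)CCC=C(C)C | intermediate
28 | primary allylic acetate of 27 | C=C(/C=C/C=C(\COC(C)=O)[C@@H]1CC[C@]2([C@H](CCCO[Si](c3ccccc3)(c3ccccc3)C(C)(C)C)/C(=C(\C)CO[Si](c3ccccc3)(c3ccccc3)C(C)(C)C)CC[C@]2(C)O[Si](CC)(CC)CC)[C@@H]1O)CCC=C(C)C | intermediate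
29 | desilylated tetraol monoacetate (C9 alkylidene CH2OH) | C=C(/C=C/C=C(\COC(C)=O)[C@@H]1CC[C@]2([C@H](CCCO)/C(=C(\C)CO)CC[C@]2(C)O)[C@@H]1O)CCC=C(C)C | intermediate
30 | CNP0204268.1 | C=C(/C=C/C=C(\COC(C)=O)[C@@H]1CC[C@]2([C@H](CCCO)/C(=C(\C)C=O)CC[C@]2(C)O)[C@@H]1O)CCC=C(C)C | target

**Count**
Total: 26 steps. Longest linear sequence: 24 steps (steps 1–4, then 7–26). Fragment B (steps 5–6) joins at step 22.

**Steps most likely to fail**

Step 12 (anodic coupling). The silyl enol ethers may be solvolysed by methanol before electron transfer, the radical cation may be captured by methanol or by a second molecule, or the anode may foul. The fallback sets out from 14. Both silyl groups are removed with KOt-Bu (2.1 equiv, THF, −78 °C) to give the dipotassium bis-enolate F1. F1 holds no carbonyl group and so cannot close by aldol reaction. It is oxidised in the same flask with CuCl2 in DMF (−78 → 0 °C), the established copper-mediated oxidative coupling of ketone enolates, and the route is rejoined at dione 15.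

Step 13 (olefination at C9). The bulky phosphonate anion may add too slowly to the flanked ketone, the base may epimerise C10 through the C9 enolate, and geometric control over the tetrasubstituted alkene may be poor. The fallback sets out from 15. Ethyl 2-(trimethylsilyl)propanoate is deprotonated with LiN(i-Pr)2 and added at −78 °C. The smaller lithium ester enolate should add to C9 to give the β-hydroxy silane F2 (as its lithium alkoxide). On warming this loses trimethylsilanolate in a Peterson olefination, and the route is rejoined at enoate 16, with geometric isomers separated as before.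

Step 19 (C–H insertion). The carbenoid may be diverted into the allylic C10–H, into ylide formation at the silyl ether oxygen, or into dimerisation. The fallback sets out from 20. Dess–Martin oxidation gives the C1 ketone F3, which can enolise only towards C2. Deprotonation with LiN(i-Pr)2 and alkylation with methyl bromoacetate give the keto ester F4; the C2 epimers can be equilibrated with base and separated. Reduction with LiBH(s-Bu)3 at −78 °C delivers hydride anti to the C2 arm to give the cis hydroxy ester F5. F5 lactonises on mild acid work-up, and the route is rejoined at lactone 23.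

**Further compounds**
F1 | step 12 | dipotassium bis-enolate derived from 14 | [K+].[K+].C1CC[C@](C(=C)[O-])([C@H](CCCO[Si](c2ccccc2)(c2ccccc2)C(C)(C)C)C(=C)[O-])[C@@H]1OC(=O)C(C)(C)C
F2 | step 13 | ethyl 2-[C9-hydroxy adduct of 15]-2-(trimethylsilyl)propanoate (mixture at the two new centres) | C1CC[C@]2([C@H](CCCO[Si](c3ccccc3)(c3ccccc3)C(C)(C)C)C(O)(C(C)([Si](C)(C)C)C(=O)OCC)CCC2=O)[C@@H]1OC(=O)C(C)(C)C
F3 | step 19 | C1 ketone from 20 | C1CC[C@]2([C@H](CCCO[Si](c3ccccc3)(c3ccccc3)C(C)(C)C)/C(=C(\C)CO[Si](c3ccccc3)(c3ccccc3)C(C)(C)C)CC[C@]2(C)O[Si](CC)(CC)CC)C1=O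
F4 | step 19 | methyl 2-[(2S)-1-oxo-spirocycle-2-yl]acetate (C2-alkylated F3) | COC(=O)C[C@@H]1CC[C@]2([C@H](CCCO[Si](c3ccccc3)(c3ccccc3)C(C)(C)C)/C(=C(\C)CO[Si](c3ccccc3)(c3ccccc3)C(C)(C)C)CC[C@]2(C)O[Si](CC)(CC)CC)C1=O
F5 | step 19 | cis hydroxy ester from F4 | COC(=O)C[C@@H]1CC[C@]2([C@H](CCCO[Si](c3ccccc3)(c3ccccc3)C(C)(C)C)/C(=C(\C)CO[Si](c3ccccc3)(c3ccccc3)C(C)(C)C)CC[C@]2(C)O[Si](CC)(CC)CC)[C@@H]1O
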